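**Retrosynthetic overview**

1. Target 19 is a cis-fused hexahydrofuro[3,2-b]furan-2-one (lactone O1–C2(=O)–C3–C3a–C6a; tetrahydrofuran C3a–O4–C5–C6–C6a). Last cut: the 6a-methyl and the first CH2 of the C12 chain are revealed together by Raney Ni from a one-sulfur bridge (6a-CH2–S–CH–C5), a temporary thiane ring that is not in the target.
2. Key disconnection: in the sulfur-bridged tricycle 18 the C6–C6a bond and the O4–C5 bond are made in one Lewis-acid cascade (ketone Prins closure, then capture of the tertiary cation by the silyl ether oxygen) from acyclic keto sulfide 16. Ring order: thiane, tetrahydrofuran, γ-lactone.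
3. Enabling feature: on the tetrahydrofuran ring the 6a-methyl and the chain on C5 are cis, 1,3 across C6, on the face opposite the lactone ring. Joined through one sulfur they form a six-membered ring that O4 can bridge only diaxially, so C5 and C6a are fixed by topology, and the C3a carbinol (Sharpless kinetic resolution) selects the enantiomer.
4. 16 comes from allylic thiol 14 (aryl Grignard + 1,11-dibromoundecane, then methacrolein, Mitsunobu) and epoxide 6 (methyl acetate + acrolein) by thiol–epoxide opening and oxidation.

Key step: step 10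

Remark: thiol 14 is used as the racemate, so 15–18 are pairs of epimers at the sulfur-bearing side-chain carbon only; that carbon becomes a CH2 group in step 11, so both epimers converge on the target.
Remark: the oxirane stereocentre of 5 and 6 is erased in step 9; only the carbinol centre is carried on.

**Route**

Step 1
Reactants: 1 methyl acetate; 2 acrolein
Product: 4 racemic methyl 3-hydroxypent-4-enoate, via lithium enolate of methyl acetate 3 (not isolated)
Conditions: LiN(iPr)2, THF, −78 °C; then 2; aq. NH4Cl
Reagents that add atoms: none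
Why: Aldol addition of the ester lithium enolate, which adds 1,2 to the enal at −78 °C; the carbinol centre is made racemic on purpose and resolved in step 2.

Step 2
Reactants: 4 racemic methyl 3-hydroxypent-4-enoate
Product: 5 methyl (3S)-3-hydroxy-3-[(2R)-oxiran-2-yl]propanoate
Conditions: Ti(OiPr)4 (20 mol %), L-(+)-diisopropyl tartrate (26 mol %), t-BuOOH (0.45 equiv), 4 Å MS, CH2Cl2, −20 °C
Reagents that add atoms: tert-butyl hydroperoxide, CC(C)(C)OO
Why: Sharpless asymmetric epoxidation run as a kinetic resolution: with the L-(+)-tartrate the (S)-enantiomer of a secondary vinyl carbinol should be epoxidised fast and erythro-selectively while the (R)-alcohol stays behind and is removed, which sets the centre that becomes C3a.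

Step 3
Reactants: 5 methyl (3S)-3-hydroxy-3-[(2R)-oxiran-2-yl]propanoate
Product: 6 methyl (3S)-3-[(2R)-oxiran-2-yl]-3-[(triethylsilyl)oxy]propanoate
Conditions: Et3SiCl, imidazole, CH2Cl2, 0 °C
Reagents that add atoms: chlorotriethylsilane, CC[Si](Cl)(CC)CC
Why: Standard silylation of a secondary alcohol; the triethylsilyl group protects the carbinol through steps 8 and 9 and is the leaving group on oxygen in step 10.

Step 4
Reactants: 7 4-(benzyloxy)phenylmagnesium bromide; 8 1,11-dibromoundecane
Product: 9 1-(benzyloxy)-4-(11-bromoundecyl)benzene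
Conditions: Li2CuCl4 (3 mol %), THF, 0 °C → rt; 8 in threefold excess, slow addition of 7
Reagents that add atoms: none
Why: Copper-catalysed coupling of a Grignard reagent with a primary alkyl bromide (Kochi type); the excess of dibromide (recovered) should hold the reaction at mono-substitution.

Step 5
Reactants: 9 1-(benzyloxy)-4-(11-bromoundecyl)benzene; 10 methacrolein
Product: 12 racemic 14-[4-(benzyloxy)phenyl]-2-methyltetradec-1-en-3-ol, via alkylmagnesium bromide 11 (not isolated)
Conditions: Mg, THF; then 10, −78 → 0 °C; aq. NH4Cl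
Reagents that add atoms: none
Why: Grignard formation and 1,2-addition to an enal; the carbinol is racemic by design because its carbon ends as a CH2 group.

Step 6
Reactants: 12 racemic 14-[4-(benzyloxy)phenyl]-2-methyltetradec-1-en-3-ol
Product: 13 racemic S-{14-[4-(benzyloxy)phenyl]-2-methyltetradec-1-en-3-yl} ethanethioate
Conditions: PPh3, DIAD, AcSH, THF, 0 °C
Reagents that add atoms: thioacetic acid, CC(=O)S
Why: Mitsunobu thioesterification, an SN2 displacement of the alkoxyphosphonium ion by thioacetate, which keeps the 1,1-disubstituted alkene in place.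

Step 7
Reactants: 13 racemic S-{14-[4-(benzyloxy)phenyl]-2-methyltetradec-1-en-3-yl} ethanethioate
Product: 14 racemic 14-[4-(benzyloxy)phenyl]-2-methyltetradec-1-ene-3-thiol
Conditions: NaOMe (1.05 equiv), MeOH/THF (degassed), 0 °C; then aq. HCl
Reagents that add atoms: none
Why: Methanolysis of a thioester (acyl transfer to methoxide), run oxygen-free so that the thiolate is not oxidised to the disulfide.

Step 8
Reactants: 14 racemic 14-[4-(benzyloxy)phenyl]-2-methyltetradec-1-ene-3-thiol; 6 methyl (3S)-3-[(2R)-oxiran-2-yl]-3-[(triethylsilyl)oxy]propanoate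
Product: 15 methyl (3S,4S)-5-({14-[4-(benzyloxy)phenyl]-2-methyltetradec-1-en-3-yl}sulfanyl)-4-hydroxy-3-[(triethylsilyl)oxy]pentanoate (both epimers at the S-bearing allylic carbon)
Conditions: Et3N (0.2 equiv), MeOH (degassed), rt
Reagents that add atoms: none
Why: Amine-catalysed SN2 opening of a terminal epoxide by a thiol at the CH2 carbon, which touches no stereocentre; the low alkoxide concentration in methanol should prevent silyl migration.

Step 9
Reactants: 15 methyl (3S,4S)-5-({14-[4-(benzyloxy)phenyl]-2-methyltetradec-1-en-3-yl}sulfanyl)-4-hydroxy-3-[(triethylsilyl)oxy]pentanoate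
Product: 16 methyl (3S)-5-({14-[4-(benzyloxy)phenyl]-2-methyltetradec-1-en-3-yl}sulfanyl)-4-oxo-3-[(triethylsilyl)oxy]pentanoate (both epimers at the S-bearing allylic carbon)
Conditions: Dess–Martin periodinane, NaHCO3, CH2Cl2, 0 °C → rt
Reagents that add atoms: none
Why: Dess–Martin oxidation of a secondary alcohol, which under buffered anhydrous conditions should leave the dialkyl sulfide, the alkene and the α-silyloxy centre untouched.

Step 10
Reactants: 16 methyl (3S)-5-({14-[4-(benzyloxy)phenyl]-2-methyltetradec-1-en-3-yl}sulfanyl)-4-oxo-3-[(triethylsilyl)oxy]pentanoate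
Product: 18 sulfur-bridged tricyclic lactone (the skeleton of 19 in which the 6a-CH2 and the side-chain carbon next to C5 are joined through sulfur; that carbon carries 11-[4-(benzyloxy)phenyl]undecyl; C3a, C5 and C6a as in 19), via bicyclic hydroxy ester 17 (not isolated)
Conditions: SnCl4 (1.5 equiv), CH2Cl2, −78 → −30 °C; aq. NaHCO3; then TsOH·H2O (cat.), CH2Cl2, rt
Reagents that add atoms: none
Why: Proposed new method: SnCl4 activates the ketone, the tethered 1,1-disubstituted alkene attacks it through its CH2 terminus (thiane ring, 6-endo Prins closure, making the C6–C6a bond), and the tertiary cation left at the methyl-bearing carbon, buffered by the ring sulfur as a thiiranium ion, is taken by the triethylsilyloxy oxygen across the ring (tetrahydrofuran ring, five-membered transannular closure, making the O4–C5 bond) with loss of Et3SiCl, after which the tertiary alkoxide closes the γ-lactone onto the cis CH2CO2Me arm (5-exo-trig, completed by TsOH). The closest known reactions are the Lewis-acid formal [3+2] annulation of α-(triethylsilyloxy) aldehydes with styrenes and allylsilanes to tetrahydrofuran-3-ols and the type 2 intramolecular ketone–ene (Prins) cyclisation of 1,1-disubstituted alkenes; their merger on a ketone carrying a tethered unactivated alkene is not known. C5 is fixed by topology, since O4 can reach the cation only from the axial position of the thiane, which puts the two sulfur-linked carbons (future 6a-methyl and future chain) cis and the C5 methyl on the lactone face. C6a is set against the existing C3a centre because the Prins addition is reversible and only the bicycle that carries the CH2CO2Me arm exo, away from the sulfur bridge, closes without strain; this is also the only epimer that can lactonise. The step needs oxygen capture to beat proton loss and chloride capture, which the 1,3-diaxial proximity of the silyl ether, its nucleofugal silyl group and the reversible sulfur participation should secure.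

Step 11
Reactants: 18 sulfur-bridged tricyclic lactone
Product: 19 plakortone N, (3aS,5S,6aS)-5-[12-(4-hydroxyphenyl)dodecyl]-5,6a-dimethyltetrahydrofuro[3,2-b]furan-2(3H)-one
Conditions: Raney Ni (W-2, excess), H2 (1 atm), EtOH, 50 °C
Reagents that add atoms: none
Why: Raney nickel hydrogenolysis should cleave both C–S bonds (the CH2–S carbon becomes the 6a-methyl, the S–CH carbon the first CH2 of the chain, which removes the only uncontrolled stereocentre) and, under H2, the aryl benzyl ether, while the lactone, the tertiary ethers and the three stereocentres are not involved.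

**Compound list**

1 | methyl acetate | COC(C)=O | starting material
2 | acrolein | C=CC=O | starting material
3 | lithium enolate of methyl acetate | C=C(OC)O[Li] | intermediate
4 | racemic methyl 3-hydroxypent-4-enoate | COC(=O)CC(O)C=C | intermediate
5 | methyl (3S)-3-hydroxy-3-[(2R)-oxiran-2-yl]propanoate | COC(=O)C[C@H](O)[C@H]1CO1 | intermediate
6 | methyl (3S)-3-[(2R)-oxiran-2-yl]-3-[(triethylsilyl)oxy]propanoate | COC(=O)C[C@H](O[Si](CC)(CC)CC)[C@H]1CO1 | intermediate
7 | 4-(benzyloxy)phenylmagnesium bromide (THF solution) | Br[Mg]c1ccc(OCc2ccccc2)cc1 | starting material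
8 | 1,11-dibromoundecane | BrCCCCCCCCCCCBr | starting material
9 | 1-(benzyloxy)-4-(11-bromoundecyl)benzene | BrCCCCCCCCCCCc1ccc(OCc2ccccc2)cc1 | intermediate
10 | methacrolein | CC(=C)C=O | starting material
11 | {11-[4-(benzyloxy)phenyl]undecyl}magnesium bromide | Br[Mg]CCCCCCCCCCCc1ccc(OCc2ccccc2)cc1 | intermediate
12 | racemic 14-[4-(benzyloxy)phenyl]-2-methyltetradec-1-en-3-ol | C=C(C)C(O)CCCCCCCCCCCc1ccc(OCc2ccccc2)cc1 | intermediate
13 | racemic S-{14-[4-(benzyloxy)phenyl]-2-methyltetradec-1-en-3-yl} ethanethioate | C=C(C)C(SC(C)=O)CCCCCCCCCCCc1ccc(OCc2ccccc2)cc1 | intermediate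
14 | racemic 14-[4-(benzyloxy)phenyl]-2-methyltetradec-1-ene-3-thiol | C=C(C)C(S)CCCCCCCCCCCc1ccc(OCc2ccccc2)cc1 | intermediate
15 | methyl (3S,4S)-5-({14-[4-(benzyloxy)phenyl]-2-methyltetradec-1-en-3-yl}sulfanyl)-4-hydroxy-3-[(triethylsilyl)oxy]pentanoate, both epimers at the S-bearing carbon | COC(=O)C[C@H](O[Si](CC)(CC)CC)[C@H](O)CSC(CCCCCCCCCCCc1ccc(OCc2ccccc2)cc1)C(C)=C | intermediate
16 | methyl (3S)-5-({14-[4-(benzyloxy)phenyl]-2-methyltetradec-1-en-3-yl}sulfanyl)-4-oxo-3-[(triethylsilyl)oxy]pentanoate, both epimers at the S-bearing carbon | COC(=O)C[C@H](O[Si](CC)(CC)CC)C(=O)CSC(CCCCCCCCCCCc1ccc(OCc2ccccc2)cc1)C(C)=C | intermediate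
17 | methyl 2-(4-{11-[4-(benzyloxy)phenyl]undecyl}-1-hydroxy-5-methyl-6-oxa-3-thiabicyclo[3.2.1]octan-7-yl)acetate; hydroxyl and CH2CO2Me cis, C1, C5 and C7 as in the SMILES (they become C6a, C5 and C3a of 19), both epimers at C4 | C[C@]1(C(CCCCCCCCCCCc3ccc(OCc4ccccc4)cc3)SC2)C[C@]2(O)[C@H](CC(=O)OC)O1 | intermediate
18 | sulfur-bridged tricyclic lactone: γ-lactone of 17 between the C1 hydroxyl and the C7 acetic ester arm; ring-fusion and quaternary centres as in 19, both epimers at the S–CH carbon | C[C@]1(C(CCCCCCCCCCCc4ccc(OCc5ccccc5)cc4)SC2)C[C@]32OC(=O)C[C@@H]3O1 | intermediate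
19 | plakortone N, (3aS,5S,6aS)-5-[12-(4-hydroxyphenyl)dodecyl]-5,6a-dimethyltetrahydrofuro[3,2-b]furan-2(3H)-one | C[C@]1(CCCCCCCCCCCCc2ccc(O)cc2)C[C@]2(C)OC(=O)C[C@@H]2O1 | target

**Step count and risks**

Total steps: 11. Longest linear sequence: 8 steps (steps 4 to 11, from 7 and 8 to 19).

Most likely to fail, first: step 10. The cation formed by the Prins closure may lose a proton or pick up chloride faster than the ether bridge closes, or the Lewis acid may be tied up by the sulfide and the ester. The fallback makes the two bonds in separate operations of known type, sets out from 16 and comes back at 18. Me2AlCl (CH2Cl2, −78 → 0 °C) promotes the type 2 intramolecular carbonyl-ene cyclisation of 16 to the thianol with an exocyclic methylene group, methyl (3S)-3-(6-{11-[4-(benzyloxy)phenyl]undecyl}-3-hydroxy-5-methylidenethian-3-yl)-3-[(triethylsilyl)oxy]propanoate F1. HF·pyridine followed by catalytic TsOH removes the silyl group and closes the γ-lactone from the tertiary hydroxyl, giving the spiro hydroxy lactone (4S)-8-{11-[4-(benzyloxy)phenyl]undecyl}-4-hydroxy-9-methylidene-1-oxa-7-thiaspiro[4.5]decan-2-one F2. Catalytic TfOH (CH2Cl2, 0 °C) then adds the secondary hydroxyl across the exocyclic alkene in the Markovnikov sense (transannular hydroalkoxylation) to give 18. Only the carbinol epimer whose hydroxyl faces the ring CH2 can bridge; the other is removed by chromatography at the stage of F2.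

Second: step 6. The activated secondary allylic alcohol may be displaced with allylic transposition (SN2') or eliminate to the diene. The fallback forms the carbon–carbon bond next to sulfur instead of the carbon–sulfur bond, sets out from 9 and comes back at 14, bypassing 12 and 13. 3-Chloro-2-methylprop-1-ene and 2-(trimethylsilyl)ethanethiol (K2CO3, DMF) give trimethyl{2-[(2-methylprop-2-en-1-yl)sulfanyl]ethyl}silane F3. Deprotonation (s-BuLi, THF, −78 °C) and α-alkylation of the thioallyl anion with bromide 9 give (2-{[14-(4-(benzyloxy)phenyl)-2-methyltetradec-1-en-3-yl]sulfanyl}ethyl)trimethylsilane F4. TBAF (THF, 50 °C) then cleaves the 2-(trimethylsilyl)ethyl group to the thiolate, and acidic work-up gives 14.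

Third: step 2. The titanium-mediated resolution of a terminal vinyl carbinol is slow, and the enantiomeric purity of the epoxy alcohol may erode through over-conversion or epoxide opening by isopropoxide. The fallback separates resolution from epoxidation, sets out from 4 and comes back at 5. Lipase-catalysed acetylation of 4 (Burkholderia cepacia lipase, vinyl acetate) is expected, by the empirical size rule for secondary alcohols, to acylate the (S)-alcohol and give methyl (3S)-3-acetoxypent-4-enoate F5, which K2CO3 in MeOH converts to methyl (3S)-3-hydroxypent-4-enoate F6. Hydroxyl-directed epoxidation (VO(acac)2, t-BuOOH, CH2Cl2) gives 5 together with its oxirane epimer, methyl (3S)-3-hydroxy-3-[(2S)-oxiran-2-yl]propanoate F7. F7 need not be separated: step 3 converts it to methyl (3S)-3-[(2S)-oxiran-2-yl]-3-[(triethylsilyl)oxy]propanoate F8, step 8 to methyl (3S,4R)-5-({14-[4-(benzyloxy)phenyl]-2-methyltetradec-1-en-3-yl}sulfanyl)-4-hydroxy-3-[(triethylsilyl)oxy]pentanoate F9, and step 9 oxidises F9 to the same ketone 16.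

**Further compounds**

F1 | step 10 | methyl (3S)-3-(6-{11-[4-(benzyloxy)phenyl]undecyl}-3-hydroxy-5-methylidenethian-3-yl)-3-[(triethylsilyl)oxy]propanoate | COC(=O)C[C@H](O[Si](CC)(CC)CC)C1(O)CSC(CCCCCCCCCCCc2ccc(OCc3ccccc3)cc2)C(=C)C1
F2 | step 10 | (4S)-8-{11-[4-(benzyloxy)phenyl]undecyl}-4-hydroxy-9-methylidene-1-oxa-7-thiaspiro[4.5]decan-2-one | O=C1C[C@H](O)C2(CSC(CCCCCCCCCCCc3ccc(OCc4ccccc4)cc3)C(=C)C2)O1
F3 | step 6 | trimethyl{2-[(2-methylprop-2-en-1-yl)sulfanyl]ethyl}silane | C=C(C)CSCC[Si](C)(C)C
F4 | step 6 | (2-{[14-(4-(benzyloxy)phenyl)-2-methyltetradec-1-en-3-yl]sulfanyl}ethyl)trimethylsilane | C=C(C)C(SCC[Si](C)(C)C)CCCCCCCCCCCc1ccc(OCc2ccccc2)cc1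
F5 | step 2 | methyl (3S)-3-acetoxypent-4-enoate | COC(=O)C[C@H](OC(C)=O)C=C
F6 | step 2 | methyl (3S)-3-hydroxypent-4-enoate | COC(=O)C[C@H](O)C=C
F7 | step 2 | methyl (3S)-3-hydroxy-3-[(2S)-oxiran-2-yl]propanoate | COC(=O)C[C@H](O)[C@@H]1CO1
F8 | step 2 | methyl (3S)-3-[(2S)-oxiran-2-yl]-3-[(triethylsilyl)oxy]propanoate | COC(=O)C[C@H](O[Si](CC)(CC)CC)[C@@H]1CO1
F9 | step 2 | methyl (3S,4R)-5-({14-[4-(benzyloxy)phenyl]-2-methyltetradec-1-en-3-yl}sulfanyl)-4-hydroxy-3-[(triethylsilyl)oxy]pentanoate | COC(=O)C[C@H](O[Si](CC)(CC)CC)[C@@H](O)CSC(CCCCCCCCCCCc1ccc(OCc2ccccc2)cc1)C(C)=C
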